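I decided to follow the coupling partner's level, not its charge, and to ask at that level which route took the dissolved substrate.

the same everywhere: solid substrate 10 mM; time 2.5 d
- alpha: coupling partner 4.00 mM
- zeta: coupling partner 12.0 mM
- eta: coupling partner 40.0 mM

    solid substrate + target → side product B (k1 = 0.0014 M⁻¹ s⁻¹)
    solid substrate ⇌ dissolved substrate, rate k2*(cs2 - [dissolved substrate]) while solid is left; crystals form when [dissolved substrate] > cs2 (cs2 = 5.0 mM, k2 = 1.1 × 10⁻⁵ s⁻¹)
    coupling partner → decomposed reagent (k3 = 1.5 × 10⁻⁵ s⁻¹)
    dissolved substrate + coupling partner → target (k4 = 0.092 M⁻¹ s⁻¹)
    2 dissolved substrate → side product A (k5 = 0.15 M⁻¹ s⁻¹)

- percent here means solid substrate units held: one side product A or side product B counts as two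
- a step written with two of one species runs at k times the square of its concentration and takes two of it each time
- solid substrate is a solid; its amount is given per volume of the solution
- at the start none of the solid substrate is in solution
- "hardly changes" means that all values lie within two and a half points (for a concentration: within two and a half percent of the largest)
- run time (alpha): 2.5 d

- amount of target at the end, in percent of the solid substrate charged for alpha, zeta, eta, in this order
- the shape of the row from first to last (rises, then falls / rises all the way / falls all the way / falls, then rises / hardly changes)

I reckoned the full pace of the solid at 0.475 d⁻¹ of its charge into solution, so my estimate for dissolving the charge was 2.10 d, or less once side product B began to take solid as well. But two routes competed for what dissolved: coupling runs with the first power of dissolved substrate, and side product A with its square. So I made the two uses equal and let them sum to the feed. That gave the square root of feed times dimerisation constant, over coupling constant: 0.987 mM. This is the break-even partner level, the partner concentration at which, with solid feeding at full pace, coupling and dimerisation use dissolved substrate equally.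

As a fraction of each flask's own partner charge, this level was 24.7% in alpha, 8.23% in zeta and 2.47% in eta. But the partner also decays, so I reckoned the time to reach that level by decay, leaving coupling's use uncounted. This gave 1.08 d for alpha, 1.93 d for zeta and 2.86 d for eta. Eta's time was longer than the feed time, and zeta's was shorter. So I expected a rising row, though my reckoning gave no percentages, since it did not follow the target's loss to side product B.

The forecast gave 11%, 30% and 53%, a row that rises all the way, holding for eta that “the partner outlasts the solid, and coupling takes nearly all the dissolved substrate”.

The simulation gave 10.5%, 29.1% and 56.1%, a row that rises all the way. At 1.25 d, eta still held 12.8% of its partner charge, more than its break-even fraction of 2.47%, and side product A stood at 0.812%. At that time zeta held 4.08%, less than its 8.23%, with side product A at 10.7%, while alpha held 1.10%, less than its 24.7%, with side product A at 30.4%.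

The constants stand for no real mixture, and the outcome is calculated.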